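## The problem

The target is a 2‑arylbenzofuran. Ring A is phloroglucinol‑derived, with free hydroxyls at C4 and C6 and a (2R)‑3‑methylbut‑3‑en‑2‑yl group at C7. It is joined through C2 to C1′ of a resorcinol ring B whose two flanking carbons, C2′ and C6′, each carry a prenyl group, so the inter‑ring bond is strongly hindered. The only stereocentre is the benzylic, allylic methine of the C7 side chain. Nothing else in the molecule can relay chirality to it, so it must be set by an external chiral reagent or catalyst and then kept away from acid and strong base. Three features limit the late chemistry: each prenyl group is ortho to a phenol and closes to a chroman under acid, the isopropenyl group is ortho to the C6 hydroxyl and closes to a dihydrofuran, and the three alkenes rule out hydrogenolysis. In ring A the carbon substituent (C7) lies between O1 and O6 and the hydrogen (C5) between O4 and O6, two positions of nearly equal electronic character that the route must tell apart. Ring B has hydrogen only at C4′, between the two oxygens, and three contiguous carbon substituents at C2′, C1′ and C6′, which is the reverse of what electrophilic prenylation of a 5‑substituted resorcinol gives. That pattern is the one formed when a 2,3,4‑trisubstituted cyclobutenone combines with a terminal silyloxyalkyne, and because ring B is symmetric it does not matter which of its oxygens arrives silylated.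

## Retrosynthesis

**Unmasking.** Target 37 is related to its ring B mono(triisopropylsilyl) ether 36 and this to the ring A bis(methoxymethyl) ether 34. Only one O–Si bond and two acetal O–CH2 bonds are cut. Two separate cuts are preferred to one global acid treatment, because fluoride and a base‑buffered silyl triflate are the mildest reagents for each group and neither puts protic acid next to the prenyl and isopropenyl groups. Compound 34 is no simpler in skeleton, but it is the stable form in which the tetraphenol can be carried. The forward steps must cleave aryl acetals and an aryl silyl ether without cyclising or shifting any alkene.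

**Ring B.** Ring B of 34 is cut at C3′–C4′, C5′–C6′ and C2′–C3′, which returns cyclobutenone 29 and the terminal siloxyalkyne 26. In the forward sense the first two bonds form in a ketene–alkyne [2+2] step and the third in a six‑electron ring closure, while the former C1–C2 bond of the four‑membered ring is given up. The neighbouring cuts are worse: cutting C2–C1′ calls for a cross‑coupling at a carbon flanked by two prenyl groups, and cutting the aryl–prenyl bonds calls for prenylation of a 5‑arylresorcinol, which goes to C4′. The chosen cut removes a whole benzene ring with five substituents and leaves a four‑membered ketone and a two‑carbon alkyne. The forward reaction must add the alkyne to the vinylketene with one regiochemistry and must work on a 3‑heteroaryl‑2,4‑dialkylcyclobutenone.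

**The hindered bond.** Cyclobutenone 29 is cut at the bond between benzofuran C2 and the ring (the future C2–C1′ bond). This gives the 2‑lithiobenzofuran 27, drawn from bromide 10, and the 3‑ethoxycyclobutenone 18, with carbinol 28 as the link. Compared with building the four‑membered ring on a 2‑alkynylbenzofuran, this cut is shorter and makes the most hindered bond of the target by adding an organolithium to an ordinary ketone carbonyl. The precursors are a benzofuran with no ring B carbon and a C14 vinylogous ester. The forward step needs clean 1,2‑addition and an acid treatment mild enough for the acetals.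

**The four‑membered ring.** Ring 18 is cut across C1–C2 and C3–C4 into prenylketene 17 and ynol ether 14. One cycloaddition then places both prenyl groups regiospecifically, which stepwise alkylation of a parent ethoxycyclobutenone would not do. Ketene 17 comes from acid chloride 16 and so from the purchased acid 15; ynol ether 14 comes from ethoxyethyne 11 and prenyl bromide 12 through acetylide 13. All are acyclic compounds of at most nine carbons. The forward reaction must trap a monoalkylketene that otherwise dimerises, and the electron‑rich ynol ether does this.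

**The siloxyalkyne.** Alkyne 26 is traced through its acetylide 25 to the 2‑bromovinyl ether 24 (the second π bond is cut, made forward by loss of HBr). Compound 24 goes back through dibromide 23 to silyl vinyl ether 22 and, via enolate 21, to tetrahydrofuran 19 and silyl chloride 20. The ester‑homologation route that serves substituted siloxyalkynes is not suited to the parent compound, so the classical halogenation–dehydrohalogenation route to alkynyl ethers is used instead. The precursors are a solvent and a silyl chloride. The forward steps need the Si–O bond to survive bromine and amide base, which is why the bulky silyl group is chosen.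

**The stereocentre.** In 10 the C–CH3 bond at the stereocentre is cut, leading to the (E)‑allylic chloride 9. Forward, a methyl Grignard reagent attacks the benzylic carbon in SN2′ fashion under a chiral copper catalyst. An aromatic Claisen rearrangement of a 2‑methylbut‑2‑enyl aryl ether would build the same side chain but gives no enantiocontrol, and coupling a preformed chiral fragment to C7 has no regiochemical handle. The cut reduces the problem to an achiral trisubstituted alkene: 9 comes from alcohol 7 through mesylate 8, 7 from ester 6, and 6 from aldehyde 5 by a C=C cut. The forward reaction needs high SN2′ and face selectivity on an aryl group with one ortho acetal (the other ortho position is the ring oxygen).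

**Ring A and the furan.** Aldehyde 5 is cut at O1–C2 to the gem‑dibromoalkene 4. Forward, copper‑mediated O‑vinylation closes the furan and leaves one bromine as the later site of lithiation. In 4 the formyl C–C bond is cut to give phenol 3. The phenol oxygen is the future O1, so its only free ortho position is the future C7, and a phenoxide‑directed formylation distinguishes C7 from C5 by mechanism; electrophilic formylation of the closed benzofuran would depend on a small electronic bias. Phenol 3 goes back by a C=C cut to salicylaldehyde 2, and 2 to 1, whose double methoxymethylation leaves free exactly the hydrogen‑bonded hydroxyl the plan needs. The forward steps require formylation next to a bulky vinyl group and tolerance of the dibromoalkene toward amine base.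

## Roads not taken

Alternative 1: The furan ring is cut at C3–C3a and O1–C7a. Forward, the enolate of the ring B methyl ketone A1 is C‑arylated at the C–I bond and then O‑arylated at the C–Br bond of the bromo‑iodoarene A2 under one palladium catalyst, giving benzofuran A3.
- Merits: both halves are simple arenes, the heterocycle forms in one operation, and the hindered C2–C1′ bond already exists in A1 as an aryl–carbonyl bond.
- Weak points: A3 has hydrogen at C7, so the branched side chain and its stereocentre would have to be added afterwards to a tetra‑acetal with three competing positions (C7, C5, C3) and no directing group. If A2 carried the side chain instead, the C–Br bond that must undergo C–O coupling would sit next to a secondary alkyl group. A1 still needs a 2,6‑diprenylated 3,5‑dioxygenated ring, so the ring B problem is only moved. The end game must free two ring B oxygens from acetals next to prenyl groups.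
- Comparison: in convergence and in the number of operations that make the heterocycle this road is better; the chosen route spends steps 2–4 on the furan. Against that, the chosen plan fixes C7 early by a directed formylation, sets the stereocentre catalytically on a small intermediate, and forms ring B with its prenyl groups already in place.

Alternative 2: Ring A is cut at C3a–C4, with the C4 and C6 oxygens reverting to carbonyl groups. Forward, the acyl Meldrum's acid A4, a 2,5‑disubstituted furan that carries ring B, is heated. It gives acylketene A5, whose enol form closes onto furan C3 by six‑electron electrocyclisation to give A6 with both ring A hydroxyls free.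
- Merits: the substitution pattern of ring A is written into the open chain, so the C5/C7 question never arises; ring A needs no protecting group; and the stereocentre could be set in the open chain by a sigmatropic rearrangement. In these respects this road is at least as good as the chosen one.
- Weak points: A5 is formed in the presence of the phenols it produces and can acylate them. Closure must occur at the β‑position of the furan ring of A5, next to a twisted aryl group. Ring B enters as a prenyl‑flanked bis‑acetal, so the last step is the acid‑sensitive deprotection the target tolerates least. The hindered furan–ring B bond still has to come from a coupling.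
- Comparison: against the cleaner ring A logic, the chosen plan never carries ring B as a prenyl‑flanked acetal, makes the hindered bond by carbonyl addition, and answers C5 versus C7 (step 3) by mechanism as well.

Alternative 3: Ring B is cut at C1′–C6′. Forward, aqueous base opens the 4‑pyrone A7 to triketone A8. An intramolecular aldol condensation between the side‑chain methylene (C6′) and the benzofuranyl ketone carbon (C1′), then dehydration and enolisation, gives A9, which has the ring A of 34 and a free ring B.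
- Merits: both ring B hydroxyls emerge unprotected, so the silyl ether and the fluoride step are saved, and no thermal step or ynol ether is needed. Here the alternative is better.
- Weak points: A8 has three enolisable positions and three carbonyl groups, so other aldol closures, reversion to A7, closure through the other enol oxygen and retro‑Claisen cleavage all compete. The carbonyl to be attacked is the least electrophilic one, conjugated to the benzofuran and next to a prenyl‑bearing carbon. The free resorcinol forms in hot base. A7 takes more steps to make than 18 and 26 together.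
- Comparison: the chosen plan pays one extra deprotection. In return, a closure whose regiochemistry nothing enforces is replaced by a pericyclic cascade with one regiochemical decision, which the polarity of the alkyne settles.

Key step: step 16

Remarks on the chemistry:
- 5‑Methylhex‑4‑enoic acid 15 is assumed to be a purchased material.
- ArA stands for 4,6‑bis(methoxymethoxy)‑7‑[(2R)‑3‑methylbut‑3‑en‑2‑yl]‑1‑benzofuran‑2‑yl.
- L* in step 8 is the biphenyl‑2,2′‑diyl phosphoramidite of bis[1‑(2‑methoxyphenyl)ethyl]amine; the amine antipode that leads to the (R) product is used, and which antipode this is has not been assigned here.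
- C4 of the four‑membered ring in 18, 28 and 29 forms without control; 29 is drawn as one epimer because both converge in step 16.

## Route

Step 1
Reactants: 1 2,4,6‑trihydroxybenzaldehyde
Product: 2 2‑hydroxy‑4,6‑bis(methoxymethoxy)benzaldehyde
Conditions: MOMCl (2.2 equiv), i‑Pr2NEt, CH2Cl2, 0 °C to 20 °C
Reagents that add atoms: chloromethyl methyl ether, COCCl
Why: Acetal protection of phenols; the para hydroxyl and one of the two equivalent ortho hydroxyls react, while the remaining ortho hydroxyl is held back by its hydrogen bond to the formyl oxygen, and this is the oxygen that later becomes O1.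

Step 2
Reactants: 2 2‑hydroxy‑4,6‑bis(methoxymethoxy)benzaldehyde
Product: 3 2‑(2,2‑dibromoethenyl)‑3,5‑bis(methoxymethoxy)phenol
Conditions: CBr4 (2 equiv), PPh3 (4 equiv), Et3N (2 equiv), CH2Cl2, 0 °C
Reagents that add atoms: carbon tetrabromide, BrC(Br)(Br)Br
Why: Ramirez dibromo‑olefination (first stage of the Corey–Fuchs sequence); the ylide formed in the flask converts the aldehyde to the 1,1‑dibromoalkene, salicylaldehydes react without protection, and Et3N shields the acetals from HBr.

Step 3
Reactants: 3 2‑(2,2‑dibromoethenyl)‑3,5‑bis(methoxymethoxy)phenol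
Product: 4 3‑(2,2‑dibromoethenyl)‑2‑hydroxy‑4,6‑bis(methoxymethoxy)benzaldehyde
Conditions: MgCl2 (2 equiv), Et3N (4 equiv), (CH2O)n (6 equiv), THF, 65 °C; aq. citric acid work‑up
Reagents that add atoms: formaldehyde (as paraformaldehyde), C=O
Why: Magnesium‑mediated ortho‑formylation of a phenol (Casnati–Skattebøl); the magnesium phenoxide delivers formaldehyde only to an ortho carbon and the single free one is the future C7, and a second formaldehyde oxidises the benzylic alkoxide to the aldehyde.

Step 4
Reactants: 4 3‑(2,2‑dibromoethenyl)‑2‑hydroxy‑4,6‑bis(methoxymethoxy)benzaldehyde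
Product: 5 2‑bromo‑4,6‑bis(methoxymethoxy)‑1‑benzofuran‑7‑carbaldehyde
Conditions: CuI (5 mol %), K3PO4 (2 equiv), THF, 80 °C
Reagents that add atoms: none
Why: Copper‑catalysed intramolecular O‑vinylation of a gem‑dibromoalkene (Ullmann‑type C–O coupling); the phenoxide replaces the bromine cis to the ring and the second bromine stays at C2 as the handle for lithiation, while the non‑enolisable aldehyde is inert to K3PO4.

Step 5
Reactants: 5 2‑bromo‑4,6‑bis(methoxymethoxy)‑1‑benzofuran‑7‑carbaldehyde
Product: 6 ethyl (2E)‑3‑[2‑bromo‑4,6‑bis(methoxymethoxy)‑1‑benzofuran‑7‑yl]‑2‑methylprop‑2‑enoate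
Conditions: Ph3P=C(CH3)CO2Et (1.5 equiv), toluene, 100 °C
Reagents that add atoms: ethyl 2‑(triphenyl‑λ5‑phosphanylidene)propanoate, CCOC(=O)C(C)=P(c1ccccc1)(c1ccccc1)c1ccccc1
Why: Wittig olefination with a stabilised ylide, which gives the (E)‑trisubstituted enoate needed for the later allylic substitution.

Step 6
Reactants: 6 ethyl (2E)‑3‑[2‑bromo‑4,6‑bis(methoxymethoxy)‑1‑benzofuran‑7‑yl]‑2‑methylprop‑2‑enoate
Product: 7 (2E)‑3‑[2‑bromo‑4,6‑bis(methoxymethoxy)‑1‑benzofuran‑7‑yl]‑2‑methylprop‑2‑en‑1‑ol
Conditions: i‑Bu2AlH (2.5 equiv), CH2Cl2, −78 °C; aq. potassium sodium tartrate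
Reagents that add atoms: none
Why: 1,2‑Reduction of the enoate to the (E)‑allylic alcohol; the vinylic bromide and the acetals are untouched at −78 °C.

Step 7
Reactants: 7 (2E)‑3‑[2‑bromo‑4,6‑bis(methoxymethoxy)‑1‑benzofuran‑7‑yl]‑2‑methylprop‑2‑en‑1‑ol
Product: 9 2‑bromo‑7‑[(1E)‑3‑chloro‑2‑methylprop‑1‑en‑1‑yl]‑4,6‑bis(methoxymethoxy)‑1‑benzofuran, via allylic mesylate 8 (not isolated)
Conditions: MsCl (1.2 equiv), LiCl (3 equiv), 2,4,6‑collidine (1.5 equiv), DMF, 0 °C; used crude
Reagents that add atoms: lithium chloride, [Li+].[Cl-]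
Why: Mesylation and in situ chloride displacement under collidine buffering convert the primary allylic alcohol to the chloride without acid and without allylic transposition.

Step 8
Reactants: 9 2‑bromo‑7‑[(1E)‑3‑chloro‑2‑methylprop‑1‑en‑1‑yl]‑4,6‑bis(methoxymethoxy)‑1‑benzofuran
Product: 10 2‑bromo‑4,6‑bis(methoxymethoxy)‑7‑[(2R)‑3‑methylbut‑3‑en‑2‑yl]‑1‑benzofuran
Conditions: MeMgBr (1.3 equiv, Et2O, slow addition), Cu(O2CC4H3S) (3 mol %), phosphoramidite L* (3.3 mol %), CH2Cl2, −78 °C
Reagents that add atoms: methylmagnesium bromide, C[Mg]Br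
Why: Copper‑catalysed enantioselective allylic alkylation (SN2′) of a β‑methyl‑γ‑aryl allylic chloride with a Grignard reagent under a chiral phosphoramidite and a monovalent copper carboxylate; methyl adds to the benzylic carbon as chloride leaves and the double bond moves to the terminal position, so the chiral catalyst sets the (R) centre, and the aryl bromide is inert to MeMgBr at −78 °C.

Step 9
Reactants: 11 ethoxyethyne; 12 1‑bromo‑3‑methylbut‑2‑ene (prenyl bromide)
Product: 14 1‑ethoxy‑5‑methylhex‑4‑en‑1‑yne, via lithium ethoxyethynide 13 (not isolated)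
Conditions: n‑BuLi, THF, −78 °C; then 12, DMPU, −78 °C to 0 °C
Reagents that add atoms: none
Why: Deprotonation of the terminal ynol ether and SN2 alkylation of the lithium acetylide by the primary allylic bromide in the presence of a dipolar cosolvent.

Step 10
Reactants: 15 5‑methylhex‑4‑enoic acid
Product: 16 5‑methylhex‑4‑enoyl chloride
Conditions: (COCl)2 (1.2 equiv), DMF (cat.), CH2Cl2, 0 °C to 20 °C; concentrate
Reagents that add atoms: oxalyl chloride, O=C(Cl)C(=O)Cl
Why: Acid chloride formation under catalytic Vilsmeier activation; the low temperature and prompt evaporation keep HCl from adding to the trisubstituted alkene.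

Step 11
Reactants: 16 5‑methylhex‑4‑enoyl chloride; 14 1‑ethoxy‑5‑methylhex‑4‑en‑1‑yne
Product: 18 3‑ethoxy‑2,4‑bis(3‑methylbut‑2‑en‑1‑yl)cyclobut‑2‑en‑1‑one (racemic), via prenylketene 17 (not isolated)
Conditions: Et3N (1.5 equiv), Et2O, 35 °C, slow addition of 16
Reagents that add atoms: none
Why: Dehydrochlorination gives the monoalkylketene, which the electron‑rich ynol ether traps in a regiospecific [2+2] cycloaddition (nucleophilic alkyne carbon to the ketene carbonyl carbon), giving the 3‑ethoxycyclobutenone with one prenyl group on C2 and the other on C4.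

Step 12
Reactants: 19 tetrahydrofuran; 20 chlorotri(propan‑2‑yl)silane
Product: 22 (ethenyloxy)tri(propan‑2‑yl)silane, via lithium ethenolate 21 (not isolated)
Conditions: n‑BuLi, THF, 35 °C; then 20, DMPU, 0 °C to 20 °C
Reagents that add atoms: none
Why: α‑Lithiation of tetrahydrofuran and [3+2] cycloreversion give ethene and the lithium enolate of acetaldehyde, which the bulky silyl chloride traps on oxygen.

Step 13
Reactants: 22 (ethenyloxy)tri(propan‑2‑yl)silane
Product: 24 [(Z)‑2‑bromoethenyl]oxy‑tri(propan‑2‑yl)silane, via dibromoethyl silyl ether 23 (not isolated)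
Conditions: Br2 (1.0 equiv), CH2Cl2, −78 °C; then Et3N (1.5 equiv), −78 °C to 20 °C
Reagents that add atoms: bromine, BrBr
Why: Halogenation–dehydrohalogenation of an enol ether; bromine adds across the double bond and Et3N removes HBr from the α‑bromo ether to give mainly the (Z)‑2‑bromovinyl ether, the bulky silyl group disfavouring attack of bromide at silicon.

Step 14
Reactants: 24 [(Z)‑2‑bromoethenyl]oxy‑tri(propan‑2‑yl)silane
Product: 26 (ethynyloxy)tri(propan‑2‑yl)silane, via lithium silyloxyethynide 25 (not isolated)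
Conditions: LiN(i‑Pr)2 (2.2 equiv), THF, −78 °C; then H2O
Reagents that add atoms: none
Why: Base‑induced anti‑elimination of HBr from a (Z)‑2‑halovinyl ether, the standard entry to alkynyl ethers; the second equivalent of amide holds the product as its acetylide until the quench, and any (E) isomer converges by α‑elimination and 1,2‑hydrogen shift.

Step 15
Reactants: 10 2‑bromo‑4,6‑bis(methoxymethoxy)‑7‑[(2R)‑3‑methylbut‑3‑en‑2‑yl]‑1‑benzofuran; 18 3‑ethoxy‑2,4‑bis(3‑methylbut‑2‑en‑1‑yl)cyclobut‑2‑en‑1‑one
Product: 29 3‑{4,6‑bis(methoxymethoxy)‑7‑[(2R)‑3‑methylbut‑3‑en‑2‑yl]‑1‑benzofuran‑2‑yl}‑2,4‑bis(3‑methylbut‑2‑en‑1‑yl)cyclobut‑2‑en‑1‑one, via aryllithium 27 (not isolated), via ethoxycyclobutenol 28 (not isolated)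
Conditions: n‑BuLi (1.05 equiv), THF, −78 °C; 18 (1.1 equiv), −78 °C; then 1 M aq. HCl, THF, 0 °C
Reagents that add atoms: water, O
Why: Bromine–lithium exchange at C2 is faster than ortho‑lithiation beside the acetals; the 2‑lithiobenzofuran adds 1,2 to the vinylogous ester carbonyl, and mild acid ionises the tertiary allylic carbinol and hydrolyses the enol ether (Stork–Danheiser‑type carbonyl transposition), which puts the benzofuran on C3 of the new cyclobutenone.

Step 16
Reactants: 29 3‑{4,6‑bis(methoxymethoxy)‑7‑[(2R)‑3‑methylbut‑3‑en‑2‑yl]‑1‑benzofuran‑2‑yl}‑2,4‑bis(3‑methylbut‑2‑en‑1‑yl)cyclobut‑2‑en‑1‑one; 26 (ethynyloxy)tri(propan‑2‑yl)silane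
Product: 34 2‑[3‑hydroxy‑2,6‑bis(3‑methylbut‑2‑en‑1‑yl)‑5‑{[tri(propan‑2‑yl)silyl]oxy}phenyl]‑4,6‑bis(methoxymethoxy)‑7‑[(2R)‑3‑methylbut‑3‑en‑2‑yl]‑1‑benzofuran, via vinylketene 30 (not isolated), via vinylcyclobutenone 31 (not isolated), via dienylketene 32 (not isolated), via cyclohexadienone 33 (not isolated)
Conditions: 26 (2 equiv), toluene, 80 °C then 110 °C, argon
Reagents that add atoms: none
Why: This is a Danheiser benzannulation of a cyclobutenone with a siloxyalkyne, a known reaction type applied here to a new substrate. Heating opens 29 by conrotatory four‑electron electrocyclic cleavage of the C1–C4 bond, the C4 prenyl group turning outward, to give vinylketene 30. The siloxyalkyne adds to the ketene C=C bond in a [2+2] step in which its unsubstituted, nucleophilic carbon bonds to the ketene carbonyl carbon (C3′–C4′) and its oxygen‑bearing carbon to the ketene α‑carbon (C5′–C6′), giving 31. Compound 31 opens again by four‑electron cleavage to dienylketene 32, which closes ring B by disrotatory six‑electron electrocyclisation between the ketene carbon and the terminal alkene carbon (C2′–C3′), and tautomerisation of dienone 33 gives the phenol. No stereocentre is created, since the sp3 carbons of 29 and 33 both become aromatic, which is why the C4 epimers converge. The one selectivity that matters, hydrogen and not a prenyl group between the two oxygens, is fixed by the polarisation of the siloxyalkyne against the electrophilic ketene carbon, and the ring opening that must place the vinyl group inward is reversible, so the unproductive rotamer is recycled. Excess alkyne limits acylation of the product phenol by 30, and the acetals, the alkenes and the remote stereocentre are expected to be inert at 110 °C in a neutral hydrocarbon.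

Step 17
Reactants: 34 2‑[3‑hydroxy‑2,6‑bis(3‑methylbut‑2‑en‑1‑yl)‑5‑{[tri(propan‑2‑yl)silyl]oxy}phenyl]‑4,6‑bis(methoxymethoxy)‑7‑[(2R)‑3‑methylbut‑3‑en‑2‑yl]‑1‑benzofuran
Product: 36 2‑[3‑hydroxy‑2,6‑bis(3‑methylbut‑2‑en‑1‑yl)‑5‑{[tri(propan‑2‑yl)silyl]oxy}phenyl]‑7‑[(2R)‑3‑methylbut‑3‑en‑2‑yl]‑1‑benzofuran‑4,6‑diol, via tris(trimethylsilyl) ether 35 (not isolated)
Conditions: Me3SiOTf (6 equiv), 2,2′‑bipyridyl (9 equiv), CH3CN, 0 °C to 20 °C; then H2O
Reagents that add atoms: none
Why: Silyl triflate/2,2′‑bipyridyl cleavage of aryl methoxymethyl ethers; the acetal oxygen is silylated, bipyridyl takes up the methoxymethyl cation and buffers the medium, and the aryl trimethylsilyl ethers hydrolyse on aqueous work‑up, so no protic acid meets the prenyl or isopropenyl groups and the hindered triisopropylsilyl ether survives.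

Step 18
Reactants: 36 2‑[3‑hydroxy‑2,6‑bis(3‑methylbut‑2‑en‑1‑yl)‑5‑{[tri(propan‑2‑yl)silyl]oxy}phenyl]‑7‑[(2R)‑3‑methylbut‑3‑en‑2‑yl]‑1‑benzofuran‑4,6‑diol
Product: 37 2‑[3,5‑dihydroxy‑2,6‑bis(3‑methylbut‑2‑en‑1‑yl)phenyl]‑7‑[(2R)‑3‑methylbut‑3‑en‑2‑yl]‑1‑benzofuran‑4,6‑diol (CNP0208883.1)
Conditions: Bu4NF (1.5 equiv), AcOH (1.5 equiv), THF, 0 °C
Reagents that add atoms: none
Why: Fluoride cleavage of the aryl silyl ether, buffered with acetic acid so that the tetraphenol is not held as its air‑sensitive phenoxide; any trimethylsilyl ether left from step 17 is cleaved as well.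

## Compound list

1 | 2,4,6‑trihydroxybenzaldehyde | O=Cc1c(O)cc(O)cc1O | starting material
2 | 2‑hydroxy‑4,6‑bis(methoxymethoxy)benzaldehyde | O=Cc1c(O)cc(OCOC)cc1OCOC | intermediate
3 | 2‑(2,2‑dibromoethenyl)‑3,5‑bis(methoxymethoxy)phenol | Oc1cc(OCOC)cc(OCOC)c1C=C(Br)Br | intermediate
4 | 3‑(2,2‑dibromoethenyl)‑2‑hydroxy‑4,6‑bis(methoxymethoxy)benzaldehyde | O=Cc1c(O)c(C=C(Br)Br)c(OCOC)cc1OCOC | intermediate
5 | 2‑bromo‑4,6‑bis(methoxymethoxy)‑1‑benzofuran‑7‑carbaldehyde | O=Cc1c(OCOC)cc(OCOC)c2cc(Br)oc12 | intermediate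
6 | ethyl (2E)‑3‑[2‑bromo‑4,6‑bis(methoxymethoxy)‑1‑benzofuran‑7‑yl]‑2‑methylprop‑2‑enoate | CCOC(=O)/C(C)=C/c1c(OCOC)cc(OCOC)c2cc(Br)oc12 | intermediate
7 | (2E)‑3‑[2‑bromo‑4,6‑bis(methoxymethoxy)‑1‑benzofuran‑7‑yl]‑2‑methylprop‑2‑en‑1‑ol | OC/C(C)=C/c1c(OCOC)cc(OCOC)c2cc(Br)oc12 | intermediate
8 | (2E)‑3‑[2‑bromo‑4,6‑bis(methoxymethoxy)‑1‑benzofuran‑7‑yl]‑2‑methylprop‑2‑en‑1‑yl methanesulfonate | CS(=O)(=O)OC/C(C)=C/c1c(OCOC)cc(OCOC)c2cc(Br)oc12 | intermediate
9 | 2‑bromo‑7‑[(1E)‑3‑chloro‑2‑methylprop‑1‑en‑1‑yl]‑4,6‑bis(methoxymethoxy)‑1‑benzofuran | ClC/C(C)=C/c1c(OCOC)cc(OCOC)c2cc(Br)oc12 | intermediate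
10 | 2‑bromo‑4,6‑bis(methoxymethoxy)‑7‑[(2R)‑3‑methylbut‑3‑en‑2‑yl]‑1‑benzofuran | C=C(C)[C@@H](C)c1c(OCOC)cc(OCOC)c2cc(Br)oc12 | intermediate
11 | ethoxyethyne | C#COCC | starting material
12 | 1‑bromo‑3‑methylbut‑2‑ene (prenyl bromide) | CC(C)=CCBr | starting material
13 | lithium ethoxyethynide | [Li]C#COCC | intermediate
14 | 1‑ethoxy‑5‑methylhex‑4‑en‑1‑yne | CCOC#CCC=C(C)C | intermediate
15 | 5‑methylhex‑4‑enoic acid | CC(C)=CCCC(=O)O | starting material
16 | 5‑methylhex‑4‑enoyl chloride | CC(C)=CCCC(=O)Cl | intermediate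
17 | 5‑methylhexa‑1,4‑dien‑1‑one (prenylketene) | CC(C)=CCC=C=O | intermediate
18 | 3‑ethoxy‑2,4‑bis(3‑methylbut‑2‑en‑1‑yl)cyclobut‑2‑en‑1‑one (racemic) | CCOC1=C(CC=C(C)C)C(=O)C1CC=C(C)C | intermediate
19 | tetrahydrofuran | C1CCOC1 | starting material
20 | chlorotri(propan‑2‑yl)silane | CC(C)[Si](Cl)(C(C)C)C(C)C | starting material
21 | lithium ethenolate | [Li]OC=C | intermediate
22 | (ethenyloxy)tri(propan‑2‑yl)silane | C=CO[Si](C(C)C)(C(C)C)C(C)C | intermediate
23 | (1,2‑dibromoethoxy)tri(propan‑2‑yl)silane | BrCC(Br)O[Si](C(C)C)(C(C)C)C(C)C | intermediate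
24 | [(Z)‑2‑bromoethenyl]oxy‑tri(propan‑2‑yl)silane | Br/C=C\O[Si](C(C)C)(C(C)C)C(C)C | intermediate
25 | lithium {[tri(propan‑2‑yl)silyl]oxy}ethynide | [Li]C#CO[Si](C(C)C)(C(C)C)C(C)C | intermediate
26 | (ethynyloxy)tri(propan‑2‑yl)silane [(triisopropylsilyloxy)ethyne] | C#CO[Si](C(C)C)(C(C)C)C(C)C | intermediate
27 | ArA–Li: {4,6‑bis(methoxymethoxy)‑7‑[(2R)‑3‑methylbut‑3‑en‑2‑yl]‑1‑benzofuran‑2‑yl}lithium | C=C(C)[C@@H](C)c1c(OCOC)cc(OCOC)c2cc([Li])oc12 | intermediate
28 | 1‑ArA‑3‑ethoxy‑2,4‑bis(3‑methylbut‑2‑en‑1‑yl)cyclobut‑2‑en‑1‑ol (diastereomer mixture at the ring carbons) | C=C(C)[C@@H](C)c1c(OCOC)cc(OCOC)c2cc(C3(O)C(CC=C(C)C)=C(OCC)C3CC=C(C)C)oc12 | intermediate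
29 | 3‑ArA‑2,4‑bis(3‑methylbut‑2‑en‑1‑yl)cyclobut‑2‑en‑1‑one (both C4 epimers, one drawn) | C=C(C)[C@@H](C)c1c(OCOC)cc(OCOC)c2cc(C3=C(CC=C(C)C)C(=O)[C@H]3CC=C(C)C)oc12 | intermediate
30 | (3Z)‑3‑ArA‑7‑methyl‑2‑(3‑methylbut‑2‑en‑1‑yl)octa‑1,3,6‑trien‑1‑one (vinylketene) | C=C(C)[C@@H](C)c1c(OCOC)cc(OCOC)c2cc(/C(=C\CC=C(C)C)C(CC=C(C)C)=C=O)oc12 | intermediate
31 | 4‑[(1Z)‑1‑ArA‑5‑methylhexa‑1,4‑dien‑1‑yl]‑4‑(3‑methylbut‑2‑en‑1‑yl)‑3‑{[tri(propan‑2‑yl)silyl]oxy}cyclobut‑2‑en‑1‑one | C=C(C)[C@@H](C)c1c(OCOC)cc(OCOC)c2cc(/C(=C\CC=C(C)C)C3(CC=C(C)C)C(=O)C=C3O[Si](C(C)C)(C(C)C)C(C)C)oc12 | intermediate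
32 | (3E,5Z)‑5‑ArA‑9‑methyl‑4‑(3‑methylbut‑2‑en‑1‑yl)‑3‑{[tri(propan‑2‑yl)silyl]oxy}deca‑1,3,5,8‑tetraen‑1‑one (dienylketene) | C=C(C)[C@@H](C)c1c(OCOC)cc(OCOC)c2cc(/C(=C\CC=C(C)C)/C(CC=C(C)C)=C(\C=C=O)O[Si](C(C)C)(C(C)C)C(C)C)oc12 | intermediate
33 | 5‑ArA‑4,6‑bis(3‑methylbut‑2‑en‑1‑yl)‑3‑{[tri(propan‑2‑yl)silyl]oxy}cyclohexa‑2,4‑dien‑1‑one (epimers at C6) | C=C(C)[C@@H](C)c1c(OCOC)cc(OCOC)c2cc(C3=C(CC=C(C)C)C(O[Si](C(C)C)(C(C)C)C(C)C)=CC(=O)C3CC=C(C)C)oc12 | intermediate
34 | 2‑[3‑hydroxy‑2,6‑bis(3‑methylbut‑2‑en‑1‑yl)‑5‑{[tri(propan‑2‑yl)silyl]oxy}phenyl]‑4,6‑bis(methoxymethoxy)‑7‑[(2R)‑3‑methylbut‑3‑en‑2‑yl]‑1‑benzofuran | C=C(C)[C@@H](C)c1c(OCOC)cc(OCOC)c2cc(-c3c(CC=C(C)C)c(O)cc(O[Si](C(C)C)(C(C)C)C(C)C)c3CC=C(C)C)oc12 | intermediate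
35 | tris(trimethylsilyl) ether of 36 (at O4, O6 and O3′) | C=C(C)[C@@H](C)c1c(O[Si](C)(C)C)cc(O[Si](C)(C)C)c2cc(-c3c(CC=C(C)C)c(O[Si](C)(C)C)cc(O[Si](C(C)C)(C(C)C)C(C)C)c3CC=C(C)C)oc12 | intermediate
36 | 2‑[3‑hydroxy‑2,6‑bis(3‑methylbut‑2‑en‑1‑yl)‑5‑{[tri(propan‑2‑yl)silyl]oxy}phenyl]‑7‑[(2R)‑3‑methylbut‑3‑en‑2‑yl]‑1‑benzofuran‑4,6‑diol | C=C(C)[C@@H](C)c1c(O)cc(O)c2cc(-c3c(CC=C(C)C)c(O)cc(O[Si](C(C)C)(C(C)C)C(C)C)c3CC=C(C)C)oc12 | intermediate
37 | 2‑[3,5‑dihydroxy‑2,6‑bis(3‑methylbut‑2‑en‑1‑yl)phenyl]‑7‑[(2R)‑3‑methylbut‑3‑en‑2‑yl]‑1‑benzofuran‑4,6‑diol | C=C(C)[C@@H](C)c1c(O)cc(O)c2cc(-c3c(CC=C(C)C)c(O)cc(O)c3CC=C(C)C)oc12 | target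

## Step count and least certain steps

Total: 18 steps. Longest linear sequence: 12 steps (steps 1–8, then 15–18). The cyclobutenone branch has three steps (9–11) and the siloxyalkyne branch three (12–14).

**Step 16 (key step).** The [2+2] cycloaddition of the congested, fully substituted vinylketene 30 may be slower than thermal loss of the siloxyalkyne or than acylation of the product phenol by 30, so the cascade may stall at partial conversion. The fallback generates the vinylketene by a different reaction at low temperature. Setting out from 29, aqueous LiOH cleaves the C1–C4 bond of the cyclobutenone to give 3‑ArA‑7‑methyl‑2‑(3‑methylbut‑2‑en‑1‑yl)octa‑2,6‑dienoic acid F1. Oxalyl chloride converts it to the dienoyl chloride F2. Dehydrochlorination of F2 with Et3N at 0–20 °C in the presence of 26 forms 30 irreversibly and at high concentration; the cycloadduct 31 is then warmed to finish the cascade, and the route is rejoined at 34.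

**Step 8.** Enantiofacial discrimination may be poor or direct SN2 substitution may compete, because the aryl group carries an ortho acetal and MeMgBr is the least selective Grignard reagent in this reaction class. The fallback is reagent‑controlled and stereospecific. Setting out from 7, Sharpless asymmetric epoxidation (Ti(Oi‑Pr)4, D‑(−)‑diethyl tartrate, t‑BuOOH) gives the (2R,3R)‑epoxy alcohol F3. Me2CuLi opens it at the benzylic carbon with inversion (the other epoxide carbon is fully substituted) to give the (2S,3S)‑diol F4. 1,1′‑Thiocarbonyldiimidazole gives the cyclic thiocarbonate F5, and Corey–Winter fragmentation with P(OMe)3 releases the 1,1‑disubstituted alkene, rejoining the route at 10.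

**Step 17.** Acetal cleavage may be incomplete, or triflic acid that escapes buffering may cyclise a prenyl group onto a ring B oxygen or the isopropenyl group onto O6. The fallback exchanges the acetals for silyl ethers before any prenyl group is present. Setting out from 10, the same silyl triflate/2,2′‑bipyridyl treatment gives 2‑bromo‑7‑[(2R)‑3‑methylbut‑3‑en‑2‑yl]‑1‑benzofuran‑4,6‑diol F6, and i‑Pr3SiOTf/2,6‑lutidine gives the bis(triisopropylsilyl) ether F7. Bromine–lithium exchange, addition to 18 and acid work‑up as in step 15 give the cyclobutenone F8, and benzannulation with 26 as in step 16 gives the tris(silyl) phenol F9. One Bu4NF/AcOH treatment then removes all three silyl groups and rejoins the route at 37.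

**Step 13.** Bromide may attack silicon in the bromonium/oxocarbenium intermediate, so the silyl group is lost instead of the dibromide forming. The fallback avoids halogenating the silyl enol ether. Setting out from 20, soft enolisation of anhydrous chloroacetaldehyde (20, NaI, Et3N, CH3CN) gives [(Z)‑2‑chloroethenyl]oxy‑tri(propan‑2‑yl)silane F10. LiN(i‑Pr)2 eliminates HCl to give acetylide 25, and protonation rejoins the route at 26.

**Step 3.** Conversion may be low because the phenol is flanked by the bulky dibromovinyl group, or the furan may close under the amine base before formylation. The fallback reverses the order. Setting out from 3, the copper‑catalysed cyclisation of step 4 gives 2‑bromo‑4,6‑bis(methoxymethoxy)‑1‑benzofuran F11. Vilsmeier–Haack formylation (POCl3, DMF; aq. NaOAc) is then expected to attack C7, which is ortho and para to the acetal oxygens and less hindered than C5, with C2 blocked by bromine; this rejoins the route at 5.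

## Further compounds

F1 | step 16 | 3‑{4,6‑bis(methoxymethoxy)‑7‑[(2R)‑3‑methylbut‑3‑en‑2‑yl]‑1‑benzofuran‑2‑yl}‑7‑methyl‑2‑(3‑methylbut‑2‑en‑1‑yl)octa‑2,6‑dienoic acid (alkene isomer mixture) | C=C(C)[C@@H](C)c1c(OCOC)cc(OCOC)c2cc(C(CCC=C(C)C)=C(CC=C(C)C)C(=O)O)oc12
F2 | step 16 | 3‑{4,6‑bis(methoxymethoxy)‑7‑[(2R)‑3‑methylbut‑3‑en‑2‑yl]‑1‑benzofuran‑2‑yl}‑7‑methyl‑2‑(3‑methylbut‑2‑en‑1‑yl)octa‑2,6‑dienoyl chloride | C=C(C)[C@@H](C)c1c(OCOC)cc(OCOC)c2cc(C(CCC=C(C)C)=C(CC=C(C)C)C(=O)Cl)oc12
F3 | step 8 | [(2R,3R)‑3‑[2‑bromo‑4,6‑bis(methoxymethoxy)‑1‑benzofuran‑7‑yl]‑2‑methyloxiran‑2‑yl]methanol | OC[C@@]1(C)O[C@@H]1c1c(OCOC)cc(OCOC)c2cc(Br)oc12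
F4 | step 8 | (2S,3S)‑3‑[2‑bromo‑4,6‑bis(methoxymethoxy)‑1‑benzofuran‑7‑yl]‑2‑methylbutane‑1,2‑diol | OC[C@@](C)(O)[C@@H](C)c1c(OCOC)cc(OCOC)c2cc(Br)oc12
F5 | step 8 | (4S)‑4‑{(1S)‑1‑[2‑bromo‑4,6‑bis(methoxymethoxy)‑1‑benzofuran‑7‑yl]ethyl}‑4‑methyl‑1,3‑dioxolane‑2‑thione | S=C1OC[C@](C)([C@@H](C)c2c(OCOC)cc(OCOC)c3cc(Br)oc23)O1
F6 | step 17 | 2‑bromo‑7‑[(2R)‑3‑methylbut‑3‑en‑2‑yl]‑1‑benzofuran‑4,6‑diol | C=C(C)[C@@H](C)c1c(O)cc(O)c2cc(Br)oc12
F7 | step 17 | 2‑bromo‑7‑[(2R)‑3‑methylbut‑3‑en‑2‑yl]‑4,6‑bis{[tri(propan‑2‑yl)silyl]oxy}‑1‑benzofuran | C=C(C)[C@@H](C)c1c(O[Si](C(C)C)(C(C)C)C(C)C)cc(O[Si](C(C)C)(C(C)C)C(C)C)c2cc(Br)oc12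
F8 | step 17 | 3‑{7‑[(2R)‑3‑methylbut‑3‑en‑2‑yl]‑4,6‑bis{[tri(propan‑2‑yl)silyl]oxy}‑1‑benzofuran‑2‑yl}‑2,4‑bis(3‑methylbut‑2‑en‑1‑yl)cyclobut‑2‑en‑1‑one (both C4 epimers) | C=C(C)[C@@H](C)c1c(O[Si](C(C)C)(C(C)C)C(C)C)cc(O[Si](C(C)C)(C(C)C)C(C)C)c2cc(C3=C(CC=C(C)C)C(=O)C3CC=C(C)C)oc12
F9 | step 17 | 2,4‑bis(3‑methylbut‑2‑en‑1‑yl)‑3‑{7‑[(2R)‑3‑methylbut‑3‑en‑2‑yl]‑4,6‑bis{[tri(propan‑2‑yl)silyl]oxy}‑1‑benzofuran‑2‑yl}‑5‑{[tri(propan‑2‑yl)silyl]oxy}phenol | C=C(C)[C@@H](C)c1c(O[Si](C(C)C)(C(C)C)C(C)C)cc(O[Si](C(C)C)(C(C)C)C(C)C)c2cc(-c3c(CC=C(C)C)c(O)cc(O[Si](C(C)C)(C(C)C)C(C)C)c3CC=C(C)C)oc12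
F10 | step 13 | [(Z)‑2‑chloroethenyl]oxy‑tri(propan‑2‑yl)silane | Cl/C=C\O[Si](C(C)C)(C(C)C)C(C)C
F11 | step 3 | 2‑bromo‑4,6‑bis(methoxymethoxy)‑1‑benzofuran | Brc1cc2c(OCOC)cc(OCOC)cc2o1
A1 | alternative 1 | 1‑[3,5‑bis(methoxymethoxy)‑2,6‑bis(3‑methylbut‑2‑en‑1‑yl)phenyl]ethan‑1‑one | CC(=O)c1c(CC=C(C)C)c(OCOC)cc(OCOC)c1CC=C(C)C
A2 | alternative 1 | 1‑bromo‑2‑iodo‑3,5‑bis(methoxymethoxy)benzene | COCOc1cc(Br)c(I)c(OCOC)c1
A3 | alternative 1 | 2‑[3,5‑bis(methoxymethoxy)‑2,6‑bis(3‑methylbut‑2‑en‑1‑yl)phenyl]‑4,6‑bis(methoxymethoxy)‑1‑benzofuran | COCOc1cc(OCOC)c2cc(-c3c(CC=C(C)C)c(OCOC)cc(OCOC)c3CC=C(C)C)oc2c1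
A4 | alternative 2 | 5‑[(3S)‑2‑{5‑[3,5‑bis(methoxymethoxy)‑2,6‑bis(3‑methylbut‑2‑en‑1‑yl)phenyl]furan‑2‑yl}‑3,4‑dimethylpent‑4‑enoyl]‑2,2‑dimethyl‑1,3‑dioxane‑4,6‑dione (epimers at C2 of the acyl chain) | C=C(C)[C@@H](C)C(C(=O)C1C(=O)OC(C)(C)OC1=O)c1ccc(-c2c(CC=C(C)C)c(OCOC)cc(OCOC)c2CC=C(C)C)o1
A5 | alternative 2 | (5S)‑4‑{5‑[3,5‑bis(methoxymethoxy)‑2,6‑bis(3‑methylbut‑2‑en‑1‑yl)phenyl]furan‑2‑yl}‑5,6‑dimethylhepta‑1,6‑diene‑1,3‑dione (acylketene) | C=C(C)[C@@H](C)C(C(=O)C=C=O)c1ccc(-c2c(CC=C(C)C)c(OCOC)cc(OCOC)c2CC=C(C)C)o1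
A6 | alternative 2 | 2‑[3,5‑bis(methoxymethoxy)‑2,6‑bis(3‑methylbut‑2‑en‑1‑yl)phenyl]‑7‑[(2R)‑3‑methylbut‑3‑en‑2‑yl]‑1‑benzofuran‑4,6‑diol | C=C(C)[C@@H](C)c1c(O)cc(O)c2cc(-c3c(CC=C(C)C)c(OCOC)cc(OCOC)c3CC=C(C)C)oc12
A7 | alternative 3 | 2‑{4,6‑bis(methoxymethoxy)‑7‑[(2R)‑3‑methylbut‑3‑en‑2‑yl]‑1‑benzofuran‑2‑yl}‑3‑(3‑methylbut‑2‑en‑1‑yl)‑6‑(4‑methylpent‑3‑en‑1‑yl)‑4H‑pyran‑4‑one | C=C(C)[C@@H](C)c1c(OCOC)cc(OCOC)c2cc(-c3oc(CCC=C(C)C)cc(=O)c3CC=C(C)C)oc12
A8 | alternative 3 | 1‑{4,6‑bis(methoxymethoxy)‑7‑[(2R)‑3‑methylbut‑3‑en‑2‑yl]‑1‑benzofuran‑2‑yl}‑9‑methyl‑2‑(3‑methylbut‑2‑en‑1‑yl)dec‑8‑ene‑1,3,5‑trione | C=C(C)[C@@H](C)c1c(OCOC)cc(OCOC)c2cc(C(=O)C(CC=C(C)C)C(=O)CC(=O)CCC=C(C)C)oc12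
A9 | alternative 3 | 5‑{4,6‑bis(methoxymethoxy)‑7‑[(2R)‑3‑methylbut‑3‑en‑2‑yl]‑1‑benzofuran‑2‑yl}‑4,6‑bis(3‑methylbut‑2‑en‑1‑yl)benzene‑1,3‑diol | C=C(C)[C@@H](C)c1c(OCOC)cc(OCOC)c2cc(-c3c(CC=C(C)C)c(O)cc(O)c3CC=C(C)C)oc12
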